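Colleterpenol is opened at the C11–C12 bond of its 14-membered ring (ring carbons C1–C14; C14 is the methine that carries the C15 carbinol): the methyl-bearing sp2 carbon C11 of the C10=C11 alkene against the sp3 methylene C12, two carbons from C14. One operation, hydroboration of a C14 vinyl group and intramolecular B-alkyl Suzuki–Miyaura coupling with an (E)-alkenyl iodide, forges this bond, closes the ring and delivers the target with the alkene geometry already in place. The acyclic precursor arises from geranylacetone and an allene-derived (Z)-allylborane, whose chair-controlled addition sets C14 and C15 and leaves exactly that vinyl group.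

Key step: step 10

Assumption: (2E,6E)-farnesyl acetate and (E)-geranylacetone are bought as single geometric isomers, and the antipode of the chiral borane in step 9 is the one that adds allyl groups to the Re face (O > CH2R > CH3) of alkyl methyl ketones.

Step 1
Reactants: 1 (2E,6E)-farnesyl acetate
Product: 3 (2E,6E)-9-(3,3-dimethyloxiran-2-yl)-3,7-dimethylnona-2,6-dien-1-ol (racemic 10,11-epoxyfarnesol), via bromohydrin acetate 2 (not isolated)
Conditions: NBS (1.1 equiv), THF/H2O, 0 °C; crude 2, then K2CO3, MeOH, rt
Reagents that add atoms: water, O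
Why: Bromohydrin formation in aqueous THF is selective for the terminal trisubstituted alkene, and K2CO3/MeOH closes the epoxide (intramolecular Williamson reaction) while transesterifying the acetate; the racemic epoxide stereocentre is destroyed in step 2.

Step 2
Reactants: 3 racemic 10,11-epoxyfarnesol
Product: 4 (4E,8E)-10-hydroxy-4,8-dimethyldeca-4,8-dienal
Conditions: H5IO6 (1.2 equiv), THF/H2O, 0 °C
Reagents that add atoms: none
Why: Periodic acid hydrolyses the trisubstituted epoxide and cleaves the glycol (Malaprade cleavage), removing the terminal C3 unit as acetone without touching the two remaining trisubstituted alkenes.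

Step 3
Reactants: 4 (4E,8E)-10-hydroxy-4,8-dimethyldeca-4,8-dienal
Product: 5 (2E,6E)-3,7-dimethylundeca-2,6-dien-10-yn-1-ol
Conditions: dimethyl (1-diazo-2-oxopropyl)phosphonate, K2CO3, MeOH, 0 °C to rt
Reagents that add atoms: dimethyl (1-diazo-2-oxopropyl)phosphonate, COP(=O)(OC)C(=[N+]=[N-])C(C)=O
Why: Seyferth–Gilbert homologation with the Ohira–Bestmann reagent should convert the aldehyde into the terminal alkyne under carbonate conditions that tolerate the free allylic alcohol.

Step 4
Reactants: 5 (2E,6E)-3,7-dimethylundeca-2,6-dien-10-yn-1-ol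
Product: 7 (2E,6E)-3,7-dimethyldodeca-2,6-dien-10-yn-1-ol, via dilithium alkoxide acetylide 6 (not isolated)
Conditions: n-BuLi (2.1 equiv), THF, −78 to 0 °C; then MeI (1.1 equiv), 0 °C to rt
Reagents that add atoms: iodomethane, CI
Why: In THF the acetylide carbon of the dianion is far more nucleophilic toward MeI than the lithium alkoxide, so acetylide alkylation should give the methyl alkyne.

Step 5
Reactants: 7 (2E,6E)-3,7-dimethyldodeca-2,6-dien-10-yn-1-ol
Product: 9 (2E,6E,10E)-11-iodo-3,7-dimethyldodeca-2,6,10-trien-1-ol, via alkenylzirconocene alkoxide 8 (not isolated)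
Conditions: Cp2Zr(H)Cl (3 equiv), THF, rt to 50 °C; then I2, THF, 0 °C
Reagents that add atoms: iodine, II
Why: Syn-hydrozirconation of the methyl alkyne with excess Cp2Zr(H)Cl (one equivalent is consumed by the hydroxyl) equilibrates zirconium to the less hindered, methyl-bearing carbon, and iodinolysis with retention should give the (E)-2-iodoalkene; trisubstituted alkenes are inert.

Step 6
Reactants: 9 (2E,6E,10E)-11-iodo-3,7-dimethyldodeca-2,6,10-trien-1-ol
Product: 10 (2E,6E,10E)-1-bromo-11-iodo-3,7-dimethyldodeca-2,6,10-triene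
Conditions: PBr3 (0.4 equiv), Et2O, −10 °C; used crude
Reagents that add atoms: phosphorus tribromide, BrP(Br)Br
Why: SN2 bromination of the primary allylic alcohol at low temperature proceeds without allylic transposition, as in the standard preparation of farnesyl bromide.

Step 7
Reactants: 10 (2E,6E,10E)-1-bromo-11-iodo-3,7-dimethyldodeca-2,6,10-triene; 11 prop-2-yn-1-ol (1.5 equiv)
Product: 12 (5E,9E,13E)-14-iodo-6,10-dimethylpentadeca-5,9,13-trien-2-yn-1-ol
Conditions: CuI (10 mol %), n-Bu4NCl, K2CO3, DMF, rt
Reagents that add atoms: none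
Why: Copper-catalysed allylation of the terminal alkyne (copper acetylide, SN2 at the primary allylic bromide) should give the skipped enyne; the alkenyl iodide does not couple without palladium at room temperature.

Step 8
Reactants: 12 (5E,9E,13E)-14-iodo-6,10-dimethylpentadeca-5,9,13-trien-2-yn-1-ol
Product: 15 (5E,9E,13E)-14-iodo-6,10-dimethylpentadeca-1,2,5,9,13-pentaene, via N-propargyl sulfonylhydrazine 13 (not isolated), via propargyl diazene 14 (not isolated)
Conditions: 2-nitrobenzenesulfonylhydrazide, PPh3, DEAD, THF, −15 °C; then 23 °C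
Reagents that add atoms: none
Why: Myers allene synthesis: Mitsunobu N-alkylation, loss of sulfinic acid to the propargylic diazene and retro-ene loss of N2 deliver hydrogen to the distal alkyne carbon and give the terminal allene regiospecifically.

Step 9
Reactants: 15 (5E,9E,13E)-14-iodo-6,10-dimethylpentadeca-1,2,5,9,13-pentaene; 16 (E)-geranylacetone
Product: 18 (3S,5E,9E,13E)-3-[(2S,5E)-2-hydroxy-6,10-dimethylundeca-5,9-dien-2-yl]-14-iodo-6,10-dimethylpentadeca-1,5,9,13-tetraene, via (Z)-allylborane 17 (not isolated)
Conditions: 10-phenyl-9-borabicyclo[3.3.2]decane (B–H, single antipode, 1.05 equiv), Et2O, −10 °C; then 16, −78 to −40 °C; MeOH, aq. NaHCO3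
Reagents that add atoms: none
Why: Kinetic hydroboration of the monosubstituted allene places boron on the terminal carbon anti to the substituent and gives the (Z)-γ-substituted allylborane, which adds to the methyl ketone in a chair Zimmerman–Traxler allylboration (Z substituent axial, ketone chain equatorial) that fixes the syn relationship of the two new stereocentres (3S and carbinol S in 18), while the cage antipode directs the allyl group to the Re face of the carbonyl; this pairs two documented uses of these boranes, kinetic allene hydroboration and allylboration of methyl ketones.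

Step 10
Reactants: 18 seco alcohol (vinyl group on C14, (E)-alkenyl iodide at C11)
Product: 20 colleterpenol, (2S)-2-[(1R,3E,7E,11E)-4,8,12-trimethylcyclotetradeca-3,7,11-trien-1-yl]-6,10-dimethylundeca-5,9-dien-2-ol (5E), via B-alkyl-9-BBN borane 19 (not isolated)
Conditions: 9-BBN (1.5 equiv), THF, 0 °C to rt; then added over 12 h to Pd(dppf)Cl2 (20 mol %), AsPh3 (40 mol %), Cs2CO3 (4 equiv), DMF/THF/H2O, 45 °C, final ca. 1 mM
Reagents that add atoms: none
Why: 9-BBN adds anti-Markovnikov to the only monosubstituted alkene and makes C12 a primary alkylborane; after borate formation, zerovalent palladium inserts into the C11–I bond, the alkyl group passes from boron to palladium within the same molecule and reductive elimination forms C11–C12. The closest known reaction type is the B-alkyl Suzuki–Miyaura macrocyclisation of ω-alkenyl (E)-2-iodoalkenes, used to close 12- to 16-membered carbocycles. The 14-membered ring is closed end to end through a 15-membered palladacycle that contracts on reductive elimination. No stereocentre is created: the C10=C11 geometry is carried with retention from the alkenyl iodide, and C14 and C15 are untouched. The step needs site-selective hydroboration, secured by the steric demand of 9-BBN against four trisubstituted alkenes and the iodoalkene, and ring closure over oligomerisation, secured by slow addition to about 1 mM. The free tertiary hydroxyl should be tolerated, since any O–B bond is hydrolysed by the aqueous base.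

Compound list
1 | (2E,6E)-farnesyl acetate | CC(=O)OC/C=C(\C)CC/C=C(\C)CCC=C(C)C | starting material
2 | (2E,6E)-10-bromo-11-hydroxy-3,7,11-trimethyldodeca-2,6-dien-1-yl acetate (racemic) | CC(=O)OC/C=C(\C)CC/C=C(\C)CCC(Br)C(C)(C)O | intermediate
3 | (2E,6E)-9-(3,3-dimethyloxiran-2-yl)-3,7-dimethylnona-2,6-dien-1-ol (racemic) | OC/C=C(\C)CC/C=C(\C)CCC1OC1(C)C | intermediate
4 | (4E,8E)-10-hydroxy-4,8-dimethyldeca-4,8-dienal | OC/C=C(\C)CC/C=C(\C)CCC=O | intermediate
5 | (2E,6E)-3,7-dimethylundeca-2,6-dien-10-yn-1-ol | OC/C=C(\C)CC/C=C(\C)CCC#C | intermediate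
6 | dilithium salt of 5 (lithium alkoxide, lithium acetylide) | [Li+].[Li+].[O-]C/C=C(\C)CC/C=C(\C)CCC#[C-] | intermediate
7 | (2E,6E)-3,7-dimethyldodeca-2,6-dien-10-yn-1-ol | OC/C=C(\C)CC/C=C(\C)CCC#CC | intermediate
8 | (E)-alkenylzirconocene chloride from 7, hydroxyl bound as zirconocene chloride alkoxide | Cl[Zr](C1C=CC=C1)(C2C=CC=C2)OC/C=C(\C)CC/C=C(\C)CC/C=C(\C)[Zr](Cl)(C3C=CC=C3)C4C=CC=C4 | intermediate
9 | (2E,6E,10E)-11-iodo-3,7-dimethyldodeca-2,6,10-trien-1-ol | OC/C=C(\C)CC/C=C(\C)CC/C=C(\C)I | intermediate
10 | (2E,6E,10E)-1-bromo-11-iodo-3,7-dimethyldodeca-2,6,10-triene | BrC/C=C(\C)CC/C=C(\C)CC/C=C(\C)I | intermediate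
11 | prop-2-yn-1-ol | C#CCO | starting material
12 | (5E,9E,13E)-14-iodo-6,10-dimethylpentadeca-5,9,13-trien-2-yn-1-ol | OCC#CC/C=C(\C)CC/C=C(\C)CC/C=C(\C)I | intermediate
13 | N-alkyl-N-(2-nitrobenzenesulfonyl)hydrazine from 12 | NN(CC#CC/C=C(\C)CC/C=C(\C)CC/C=C(\C)I)S(=O)(=O)c1ccccc1[N+](=O)[O-] | intermediate
14 | propargylic monoalkyl diazene from 13 | N=NCC#CC/C=C(\C)CC/C=C(\C)CC/C=C(\C)I | intermediate
15 | (5E,9E,13E)-14-iodo-6,10-dimethylpentadeca-1,2,5,9,13-pentaene | C=C=CC/C=C(\C)CC/C=C(\C)CC/C=C(\C)I | intermediate
16 | (E)-geranylacetone, (5E)-6,10-dimethylundeca-5,9-dien-2-one | CC(=O)CC/C=C(\C)CCC=C(C)C | starting material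
17 | B-[(2Z,5E,9E,13E)-14-iodo-6,10-dimethylpentadeca-2,5,9,13-tetraen-1-yl]-10-phenyl-9-borabicyclo[3.3.2]decane (cage configuration as in the reagent antipode) | C(/C=C\C/C=C(\C)CC/C=C(\C)CC/C=C(\C)I)B1C(c2ccccc2)C2CCCC1CCC2 | intermediate
18 | (3S,5E,9E,13E)-3-[(2S,5E)-2-hydroxy-6,10-dimethylundeca-5,9-dien-2-yl]-14-iodo-6,10-dimethylpentadeca-1,5,9,13-tetraene | CC(C)=CCC/C(C)=C/CC[C@](C)(O)[C@H](C=C)C/C=C(\C)CC/C=C(\C)CC/C=C(\C)I | intermediate
19 | 9-BBN adduct of 18 (boron on the terminal carbon of the former vinyl group) | CC(C)=CCC/C(C)=C/CC[C@](C)(O)[C@H](CCB1C2CCCC1CCC2)C/C=C(\C)CC/C=C(\C)CC/C=C(\C)I | intermediate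
20 | colleterpenol, (2S)-2-[(1R,3E,7E,11E)-4,8,12-trimethylcyclotetradeca-3,7,11-trien-1-yl]-6,10-dimethylundeca-5,9-dien-2-ol (5E) | CC(C)=CCC/C(C)=C/CC[C@](C)(O)[C@H]1C/C=C(\C)CC/C=C(\C)CC/C=C(\C)CC1 | target

Total step count: 10. Longest linear sequence: 10 steps (1 to 20); 11 and 16 enter as purchased building blocks.

Steps most likely to fail

Step 10. Intermolecular coupling may outrun ring closure and give oligomers, the alkylpalladium may be lost to protodeboronation or β-hydride elimination, and O-borylation of the tertiary hydroxyl may slow the hydroboration. The fallback sets out from 19 and returns at 20; it forms the same C11–C12 bond through an isolated alkylzinc instead of the borane. Oxidation of 19 (NaBO3·4H2O, THF/H2O) should give the iodo diol F1. Appel iodination (I2, PPh3, imidazole) of the primary hydroxyl should give the primary iodide F2. Silylation of the tertiary hydroxyl (TMSOTf, 2,6-lutidine, −78 °C) should give the trimethylsilyl ether F3. Zinc insertion into the alkyl iodide (Zn dust, LiCl, THF, 25 °C, where the alkenyl iodide is much slower) should give the alkylzinc iodide F4. Slow addition of F4 to Pd2(dba)3/P(2-furyl)3 in THF/NMP at 40 °C (intramolecular Negishi coupling) should close the ring to the silyl ether of colleterpenol F5. TBAF in THF then gives 20.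

Step 9. Facial discrimination between the methyl group and the primary alkyl chain of the ketone may be poor, which lowers both the enantiomeric and the diastereomeric purity. The (Z)-allylborane may isomerise to the (E)-isomer by 1,3-boratropic shift before it adds, and the hindered γ-substituted reagent may add slowly. The fallback sets out from 15 and 16 and returns at 18; it replaces the stoichiometric allylborane by a catalytic allylcopper. Copper hydride-catalysed reductive coupling of the allene with the ketone (Cu(OAc)2 5 mol %, Ph-BPE in the antipode that gives Re-face addition, (MeO)2MeSiH, THF, rt) is known to give branched tertiary homoallylic alcohols with both stereocentres set by the ligand. It should deliver the silyl ether F6, which NH4F in MeOH converts into 18.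

Step 5. Regiocontrol of the hydrozirconation may be incomplete, with zirconium partly on C10, and the regioisomeric iodide would be carried into a constitutional isomer of the macrocycle. The fallback sets out from 5 and returns at 9; it fixes the regiochemistry with silicon. Bis-silylation of the dianion of 5 (n-BuLi 2.1 equiv, TMSCl) should give the bis-silylated alkyne F7. Anti-hydroalumination with i-Bu2AlH in heptane at 50 °C places aluminium on the silyl-bearing carbon, and MeLi then MeI methylates the alanate with retention to give the O-silylated vinylsilane F8. K2CO3 in MeOH frees the vinylsilane alcohol F9. Iododesilylation with NIS in MeCN/ClCH2CN at 0 °C proceeds with retention and gives 9.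

Further compounds
F1 | step 10 | (3S)-seco iodo diol, primary alcohol from oxidation of 19 | CC(C)=CCC/C(C)=C/CC[C@](C)(O)[C@H](CCO)C/C=C(\C)CC/C=C(\C)CC/C=C(\C)I
F2 | step 10 | primary alkyl iodide from F1 | CC(C)=CCC/C(C)=C/CC[C@](C)(O)[C@H](CCI)C/C=C(\C)CC/C=C(\C)CC/C=C(\C)I
F3 | step 10 | trimethylsilyl ether of F2 | CC(C)=CCC/C(C)=C/CC[C@](C)(O[Si](C)(C)C)[C@H](CCI)C/C=C(\C)CC/C=C(\C)CC/C=C(\C)I
F4 | step 10 | alkylzinc iodide from F3 | CC(C)=CCC/C(C)=C/CC[C@](C)(O[Si](C)(C)C)[C@H](CC[Zn]I)C/C=C(\C)CC/C=C(\C)CC/C=C(\C)I
F5 | step 10 | trimethylsilyl ether of colleterpenol | CC(C)=CCC/C(C)=C/CC[C@](C)(O[Si](C)(C)C)[C@H]1C/C=C(\C)CC/C=C(\C)CC/C=C(\C)CC1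
F6 | step 9 | dimethoxy(methyl)silyl ether of 18 | CC(C)=CCC/C(C)=C/CC[C@](C)(O[Si](C)(OC)OC)[C@H](C=C)C/C=C(\C)CC/C=C(\C)CC/C=C(\C)I
F7 | step 5 | O,C-bis(trimethylsilyl) derivative of 5 | C[Si](C)(C)OC/C=C(\C)CC/C=C(\C)CCC#C[Si](C)(C)C
F8 | step 5 | trimethylsilyl ether of (2E,6E,10E)-3,7-dimethyl-11-(trimethylsilyl)dodeca-2,6,10-trien-1-ol (silicon trans to the chain) | C[Si](C)(C)OC/C=C(\C)CC/C=C(\C)CC/C=C(\C)[Si](C)(C)C
F9 | step 5 | (2E,6E,10E)-3,7-dimethyl-11-(trimethylsilyl)dodeca-2,6,10-trien-1-ol | OC/C=C(\C)CC/C=C(\C)CC/C=C(\C)[Si](C)(C)C
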